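**Retrosynthetic overview**

- Feature: on the benzo ring, Br sits on C4 and on C6, either side of C5–H and each 1,3 to C7a (the carbon bearing N1). N1 steers electrophiles to C5 and C7, so both C–Br bonds are made as the two ortho positions of a nitrogen lent to C5 and removed afterwards.
- Target ⇒ racemic 4,6-dibromo-3-(methylsulfanyl)oxindole (C2–Br and C2=C3 from the lactam C=O with POBr3) ⇒ 4,6-dibromooxindole (C3–S from the enolate and MeSSMe).
- 4,6-Dibromooxindole ⇒ 5-amino-4,6-dibromooxindole (C5–H from C5–NH2 via the diazonium salt) ⇒ 5-aminooxindole + Br2 (C4–Br and C6–Br, amine-directed).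
- Ring order: no ring is built. The benzo ring and the five-membered lactam ring are bought together as the oxindole, and the lactam ring becomes the aromatic pyrrole ring only in the last step.

Key step: step 1

Remark: the target is achiral; the one stereocentre on the way (C3 of the sulfenylated oxindole) is made racemic and vanishes on aromatisation. 5-Aminoindolin-2-one is taken as a purchasable compound.

**Route**

Step 1
Reactants: 1 5-aminoindolin-2-one; 2 bromine
Product: 4 5-amino-4,6-dibromoindolin-2-one, via 5-amino-6-bromoindolin-2-one 3 (not isolated)
Conditions: Br2 (2.05 equiv), NaOAc (2.2 equiv), AcOH, 15 °C → rt; aq Na2S2O3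
Reagents that add atoms: bromine, BrBr
Why: Twofold electrophilic aromatic substitution: the NH2 group on C5 outranks every other substituent of the benzo ring as a donor and stabilises the arenium ions for bromine attack at its two ortho carbons, so the less hindered C6 should react first (3) and C4 second (4), with acetate taking up the HBr so the amine stays free. The closest known reaction type is the ortho,ortho-dibromination of para-substituted anilines with bromine in acetic acid, 4-aminoacetanilide being the open-chain model of 1. No ring is closed and no stereocentre is formed; the step makes only the C4–Br and C6–Br bonds. The selectivity needed is C4 and C6 over C7 and over the C3 methylene: the carbon para to the amine (C7a) already bears N1, C7 is activated only by the acylated N1, a much weaker donor than NH2, and at the lactam oxidation level C2/C3 lack the nucleophilicity of an indole pyrrole ring, the amide enolising too slowly in buffered acetic acid to take up bromine. Exact stoichiometry and a temperature at or below ambient should keep a third bromine off C7 and C3.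

Step 2
Reactants: 4 5-amino-4,6-dibromoindolin-2-one
Product: 6 4,6-dibromoindolin-2-one, via 4,6-dibromo-2-oxoindoline-5-diazonium hydrogen sulfate 5 (not isolated)
Conditions: NaNO2 (1.05 equiv), conc. H2SO4, AcOH, 0–5 °C; then 50% aq H3PO2 (10 equiv), 0 °C → rt
Reagents that add atoms: none
Why: Diazotisation with preformed nitrosylsulfuric acid followed by hypophosphorous acid hydrodediazoniation (radical chain, the aryl radical from 5 taking hydrogen from H3PO2) is the standard deamination of weakly basic 2,6-dibromoanilines; one equivalent of nitrite at 0–5 °C should react with the primary amine far faster than with the slowly enolising lactam CH2, and the chloride-free medium avoids exchange of the ortho bromines activated by the diazonium group.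

Step 3
Reactants: 6 4,6-dibromoindolin-2-one; 7 dimethyl disulfide
Product: 10 racemic 4,6-dibromo-3-(methylsulfanyl)indolin-2-one, via potassium 4,6-dibromo-1H-indol-2-olate 8 (not isolated), via potassium 4,6-dibromo-3-(methylsulfanyl)-1H-indol-2-olate 9 (not isolated)
Conditions: KOt-Bu (2.2 equiv), THF–DMF (4:1), Ar, 0 °C; MeSSMe (1.05 equiv), 0 °C → rt; aq NH4Cl
Reagents that add atoms: dimethyl disulfide, CSSC
Why: Alpha-sulfenylation of an amide enolate with a disulfide: enolate 8 attacks the S–S bond through C3, the second equivalent of base stores the more acidic product as enolate 9, and the methanethiolate released should strip any 3,3-bis(methylsulfanyl) material back to 9, so the mono-sulfide is the thermodynamic outcome; the C3 stereocentre is formed racemic without control because step 4 removes it.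

Step 4
Reactants: 10 racemic 4,6-dibromo-3-(methylsulfanyl)indolin-2-one; 11 phosphorus oxybromide
Product: 12 2,4,6-tribromo-3-(methylsulfanyl)-1H-indole
Conditions: POBr3 (2.5 equiv), imidazole (1.2 equiv), ClCH2CH2Cl, 80 °C; then ice-water, aq NaHCO3 wash
Reagents that add atoms: phosphorus oxybromide, O=P(Br)(Br)Br
Why: Deoxybromination of a lactam, the known conversion of oxindoles into 2-bromoindoles: O-phosphorylation, bromide attack at C2 and loss of the C3 proton should give the aromatic 2-bromoindole, with the thioether and aryl bromides inert and imidazole buffering the HBr.

**Compound list**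

1 | 5-aminoindolin-2-one (5-aminooxindole) | Nc1ccc2NC(=O)Cc2c1 | starting material
2 | bromine | BrBr | starting material
3 | 5-amino-6-bromoindolin-2-one (not isolated) | Nc1cc2CC(=O)Nc2cc1Br | intermediate
4 | 5-amino-4,6-dibromoindolin-2-one | Nc1c(Br)cc2NC(=O)Cc2c1Br | intermediate
5 | 4,6-dibromo-2-oxoindoline-5-diazonium hydrogen sulfate (not isolated) | N#[N+]c1c(Br)cc2NC(=O)Cc2c1Br.OS(=O)(=O)[O-] | intermediate
6 | 4,6-dibromoindolin-2-one | O=C1Cc2c(Br)cc(Br)cc2N1 | intermediate
7 | dimethyl disulfide | CSSC | starting material
8 | potassium 4,6-dibromo-1H-indol-2-olate (not isolated) | [K+].[O-]c1cc2c(Br)cc(Br)cc2[nH]1 | intermediate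
9 | potassium 4,6-dibromo-3-(methylsulfanyl)-1H-indol-2-olate (not isolated) | [K+].CSc1c([O-])[nH]c2cc(Br)cc(Br)c12 | intermediate
10 | racemic 4,6-dibromo-3-(methylsulfanyl)indolin-2-one | CSC1C(=O)Nc2cc(Br)cc(Br)c21 | intermediate
11 | phosphorus oxybromide (POBr3) | O=P(Br)(Br)Br | starting material
12 | 2,4,6-tribromo-3-(methylsulfanyl)-1H-indole | CSc1c(Br)[nH]c2cc(Br)cc(Br)c12 | target

**Summary and risks**

Total step count: 4. Longest linear sequence: 4 steps (1 → 4 → 6 → 10 → 12).

Steps most likely to fail, in this order: step 3, step 2, step 4.

First, step 3. The stabilised indol-2-olate may attack the S–S bond only sluggishly, or the product enolate may take up a second methylsulfanyl group faster than thiolate removes it. The fallback moves C–S bond formation to the indole stage, where C3 is a strong carbon nucleophile and can react only once. It sets out from 6. With POBr3 and imidazole in ClCH2CH2Cl at 80 °C (the reaction of step 4), 6 should give 2,4,6-tribromo-1H-indole F1. Methanesulfenyl chloride F2, made at −20 °C in CH2Cl2 from dimethyl disulfide 7 and SO2Cl2, is added to F1 at −78 °C, and the mixture is warmed to −20 °C and quenched with aqueous NaHCO3. Electrophilic substitution at C3, the only free pyrrole carbon, should give the target, so the fallback comes back to the route at 12.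

Second, step 2. Nitrosation of the C3 methylene (on the way to the isatin 3-oxime), or azo coupling of the diazonium ion with the enol, may compete with clean N-diazotisation and reduction. The fallback postpones the deamination until C2 and C3 carry no hydrogen. It sets out from 4.
- Sulfenylation: 4 is deprotonated with KOt-Bu to potassium 5-amino-4,6-dibromo-1H-indol-2-olate F3 and sulfenylated with 7 under the conditions of step 3. Through potassium 5-amino-4,6-dibromo-3-(methylsulfanyl)-1H-indol-2-olate F4 this should give racemic 5-amino-4,6-dibromo-3-(methylsulfanyl)indolin-2-one F5.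
- Aromatisation: POBr3/imidazole as in step 4 should give 5-amino-2,4,6-tribromo-3-(methylsulfanyl)-1H-indole F6. The amino group is shielded by its two ortho bromines, and any N–P adduct should be hydrolysed on aqueous work-up.
- Deamination: tert-butyl nitrite in THF at 60 °C removes the amino group by radical hydrodediazoniation with THF as hydrogen donor, and the fallback comes back to the route at 12.

Third, step 4. Activation of the crowded lactam (C3–SMe next to the peri C4–Br) may stall, or HBr released at 80 °C may degrade the acid-sensitive 2-bromoindole or cleave the C3–S bond. The fallback makes the C2–Br bond by electrophilic bromination instead of deoxybromination. It sets out from 10. The lactam is reduced with BH3·THF (THF, 0 °C → rt; acidic work-up dehydrates the 2-hydroxyindoline) to 4,6-dibromo-3-(methylsulfanyl)-1H-indole F7. N-Bromosuccinimide (1.0 equiv, CH2Cl2, 0 °C) should then brominate C2, the only free pyrrole position of this 3-substituted indole, and the fallback comes back to the route at 12.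

**Further compounds**

F1 | step 3 | 2,4,6-tribromo-1H-indole | Brc1cc(Br)c2cc(Br)[nH]c2c1
F2 | step 3 | methanesulfenyl chloride | CSCl
F3 | step 2 | potassium 5-amino-4,6-dibromo-1H-indol-2-olate | [K+].[O-]c1cc2c(Br)c(N)c(Br)cc2[nH]1
F4 | step 2 | potassium 5-amino-4,6-dibromo-3-(methylsulfanyl)-1H-indol-2-olate | [K+].CSc1c([O-])[nH]c2cc(Br)c(N)c(Br)c12
F5 | step 2 | racemic 5-amino-4,6-dibromo-3-(methylsulfanyl)indolin-2-one | CSC1C(=O)Nc2cc(Br)c(N)c(Br)c21
F6 | step 2 | 5-amino-2,4,6-tribromo-3-(methylsulfanyl)-1H-indole | CSc1c(Br)[nH]c2cc(Br)c(N)c(Br)c12
F7 | step 4 | 4,6-dibromo-3-(methylsulfanyl)-1H-indole | CSc1c[nH]c2cc(Br)cc(Br)c12
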